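Everything rests on cutting ring A at C8–C8a and C4a–C5. The feature used is the 1,3,5-oxygenation of ring A (O1 on C8a, O7, O5) with a carbon branch at C8. The segment C5–C6–C7–C8, carrying hydroxyl, hydrogen, methoxy and prenyl, has the substitution of a γ-prenylated β-methoxy vinylketene acetal made from acetoacetate. In one operation this diene adds across the enol-ether double bond (future C4a=C8a) of an enantiopure ring-C dihydropyranone. Loss of a nucleofuge and of methanol then aromatises the new ring, with prenyl position and O5/O7 differentiation already built in. The precursor is a (2R,3R)-2-aryl-3-silyloxy-2,3-dihydropyran-4-one whose C5 (future C4a) bears a phenylsulfinyl group, which activates the alkene and leaves by syn elimination.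

Key step: step 10

Abbreviations and numbering: Ar = 3-(tert-butyldimethylsilyloxy)-4-methoxyphenyl; TBS = tert-butyldimethylsilyl; TMS = trimethylsilyl; prenyl = 3-methylbut-2-enyl. Monocyclic pyranones are numbered O1, C2–C6. Pyranone C5 and C6 become C4a and C8a in the flavanone numbering used for the bicyclic compounds.

Assumption: (S)-BINOL/titanium is taken to direct the diene to the Si face of the silylated aldehyde, as in related BINOL–titanium carbonyl additions. If the first run shows the opposite sense, (R)-BINOL is used and nothing else changes.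

**Step 1**
Reactants: 1 isovanillin
Product: 2 3-(tert-butyldimethylsilyloxy)-4-methoxybenzaldehyde
Conditions: TBSCl, imidazole, CH2Cl2, rt
Reagents that add atoms: TBSCl, CC(C)(C)[Si](C)(C)Cl
Why: Imidazole-promoted O-silylation (silyl ether protection) masks the acidic phenol, which would otherwise quench the titanium catalyst, the amide base and the ketene acetal used later.

**Step 2**
Reactants: 2 3-(tert-butyldimethylsilyloxy)-4-methoxybenzaldehyde; 3 (E)-1-methoxy-3-(trimethylsilyloxy)buta-1,3-diene (Danishefsky's diene)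
Product: 5 (S)-2-Ar-2,3-dihydro-4H-pyran-4-one, via silylated aldol adduct 4 (not isolated)
Conditions: (S)-BINOL (20 mol %), Ti(OiPr)4 (10 mol %), 4 Å MS, Et2O, −20 °C; then TFA, CH2Cl2, 0 °C
Reagents that add atoms: none
Why: This is a catalytic asymmetric hetero-Diels–Alder reaction in its Mukaiyama-aldol/cyclisation form, established for aromatic aldehydes: the BINOL–titanium complex shields one aldehyde face so that the diene terminus attacks the Si face and sets C2 as S (the spatial arrangement of 2R in the target), acid then closes the ring by oxa-Michael addition and loss of methanol, and the parent diene is used because an endo-selective cycloaddition of a 4-oxygenated diene would give the unwanted 2,3-cis relationship.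

**Step 3**
Reactants: 5 (S)-2-Ar-2,3-dihydro-4H-pyran-4-one
Product: 7 (2R,3R)-2-Ar-3-hydroxy-2,3-dihydro-4H-pyran-4-one, via sodium enolate 6 (not isolated)
Conditions: NaHMDS, THF, −78 °C; 2-(phenylsulfonyl)-3-phenyloxaziridine, −78 °C; AcOH, −78 °C
Reagents that add atoms: 2-(phenylsulfonyl)-3-phenyloxaziridine, O=S(=O)(c1ccccc1)N1OC1c1ccccc1
Why: In this Davis α-hydroxylation of the kinetic cross-conjugated enolate, C3 is the only enolisable position, the oxaziridine approaches the nearly planar 2H-pyran-4-olate anti to the C2 aryl group and so sets C3 as R (2,3-trans), and keeping the whole sequence at −78 °C suppresses ring opening of the enolate by loss of O1.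

**Step 4**
Reactants: 7 (2R,3R)-2-Ar-3-hydroxy-2,3-dihydro-4H-pyran-4-one
Product: 8 (2R,3R)-2-Ar-3-(tert-butyldimethylsilyloxy)-2,3-dihydro-4H-pyran-4-one
Conditions: TBSOTf, 2,6-lutidine, CH2Cl2, −78 → 0 °C
Reagents that add atoms: TBSOTf, CC(C)(C)[Si](C)(C)OS(=O)(=O)C(F)(F)F
Why: Silyl triflate/lutidine silylation of a hindered α-ketol is fast at low temperature and too weakly basic to epimerise C3, and a silyl ether, unlike an ester, is a poor leaving group that does not invite aromatisation to the 4-pyranone.

**Step 5**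
Reactants: 8 (2R,3R)-2-Ar-3-(tert-butyldimethylsilyloxy)-2,3-dihydro-4H-pyran-4-one
Product: 10 (2R,3R)-2-Ar-3-(tert-butyldimethylsilyloxy)-5-(phenylsulfanyl)-2,3-dihydro-4H-pyran-4-one, via chloro sulfide adduct 9 (not isolated)
Conditions: PhSH, NCS, CH2Cl2, 0 °C (gives PhSCl); 8, −78 → 0 °C; Et3N, 0 °C
Reagents that add atoms: thiophenol, Sc1ccccc1 (delivered as benzenesulfenyl chloride, ClSc1ccccc1)
Why: In this electrophilic α-sulfenylation of a vinylogous ester by addition–elimination, the sulfenyl chloride attacks the nucleophilic C5 of the enol ether, chloride caps C6, triethylamine removes the now acidic C5–H and expels chloride (a far better leaving group than O1), and the aryl ring is inert to PhSCl without a Lewis acid.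

**Step 6**
Reactants: 10 (2R,3R)-2-Ar-3-(tert-butyldimethylsilyloxy)-5-(phenylsulfanyl)-2,3-dihydro-4H-pyran-4-one
Product: 11 (2R,3R)-2-Ar-3-(tert-butyldimethylsilyloxy)-5-(phenylsulfinyl)-2,3-dihydro-4H-pyran-4-one (both sulfur epimers)
Conditions: mCPBA (1.0 equiv), NaHCO3, CH2Cl2, −78 → −30 °C
Reagents that add atoms: mCPBA, O=C(OO)c1cccc(Cl)c1
Why: One equivalent of peracid at low temperature oxidises the sulfide to the sulfoxide chemoselectively, because sulfur is far more nucleophilic than the acceptor-substituted alkene or the arene, and the new sulfur stereocentre is not controlled since it is lost in step 10.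

**Step 7**
Reactants: 12 methyl acetoacetate; 13 prenyl bromide
Product: 15 methyl 7-methyl-3-oxooct-6-enoate, via acetoacetate dianion 14 (not isolated)
Conditions: NaH, THF, 0 °C; n-BuLi, 0 °C; 13, 0 °C → rt; 1 M HCl
Reagents that add atoms: none
Why: In the γ-alkylation of the acetoacetate dianion, the more basic terminal carbanion reacts selectively with the allylic bromide by SN2.

**Step 8**
Reactants: 15 methyl 7-methyl-3-oxooct-6-enoate
Product: 17 methyl (E)-3-methoxy-7-methylocta-2,6-dienoate, via dimethyl ketal 16 (not isolated)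
Conditions: HC(OMe)3, H2SO4 (cat.), MeOH, rt; distillation
Reagents that add atoms: trimethyl orthoformate, COC(OC)OC
Why: Acid-catalysed orthoformate ketalisation and loss of methanol give the conjugated enol ether, the thermodynamically favoured E isomer places C4 syn to the ester for the next deprotonation, and catalytic acid at room temperature leaves the trisubstituted alkene alone.

**Step 9**
Reactants: 17 methyl (E)-3-methoxy-7-methylocta-2,6-dienoate
Product: 19 (3Z)-1,3-dimethoxy-7-methyl-1-(trimethylsilyloxy)octa-1,3,6-triene, via lithium dienolate 18 (not isolated)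
Conditions: LDA, THF, −78 °C; TMSCl, −78 °C → rt; non-aqueous work-up
Reagents that add atoms: TMSCl, C[Si](C)(C)Cl
Why: Ester-directed kinetic γ-deprotonation of a β-methoxy enoate and O-silylation of the dienolate is the standard preparation of Brassard-type vinylketene acetals, and allylic strain should place the prenyl chain trans to C2 (3Z), the geometry that can reach the s-cis conformation.

**Step 10**
Reactants: 11 (2R,3R)-2-Ar-3-(tert-butyldimethylsilyloxy)-5-(phenylsulfinyl)-2,3-dihydro-4H-pyran-4-one; 19 (3Z)-1,3-dimethoxy-7-methyl-1-(trimethylsilyloxy)octa-1,3,6-triene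
Product: 23 (2R,3R)-2-Ar-3-(tert-butyldimethylsilyloxy)-5-hydroxy-7-methoxy-8-prenylchroman-4-one, via cycloadduct 20 (not isolated), via dienyl ketal 21 (not isolated), via aryl trimethylsilyl ether 22 (not isolated)
Conditions: 19 (3 equiv), PhMe, 90 °C, sealed tube; then 5% aq citric acid, THF, rt
Reagents that add atoms: none
Why: Proposed new method: the pyranone C5=C6 bond of 11, polarised by the C4 carbonyl and the sulfinyl group, should accept the electron-rich diene 19 in a strongly asynchronous normal-demand [4+2] cycloaddition in which the prenyl-bearing terminus C4 of 19 bonds first to C6 (C8–C8a) and the ketene-acetal carbon C1 then bonds to C5 (C4a–C5), so that ring A is closed as a six-membered carbocycle by intermolecular cycloaddition (20). Suprafacial addition leaves the C8a hydrogen and the C4a sulfinyl group cis, exactly the geometry of a thermal syn (Ei) elimination, so PhSOH is lost at the reaction temperature; a halide at C4a would have neither an anti-periplanar nor an acidic hydrogen next to it, which is why sulfur is chosen as the leaving group. In the resulting 21, O1 sits again on an sp2 carbon of a vinylogous ester and can no longer be expelled, and ionisation of the C5 ketal with loss of the doubly allylic C8 hydrogen removes methanol to give arene 22, whose aryl O–TMS bond is hydrolysed on the mild acidic work-up while both TBS ethers persist. The closest known reaction types are the Diels–Alder/aromatisation of Brassard-type vinylketene acetals with halo- or sulfinylquinones and the cycloaddition of 3-sulfinyl- and 3-acylchromones with silyloxydienes, but a monocyclic 2,3-dihydropyran-4-one has not served as the dienophile in such a benzannulation. No stereocentre survives from this step, since C4a, C5, C8, C8a and sulfur all become planar or leave, so facial and endo/exo selectivity do not matter, and C2 and C3 are spectators under neutral conditions. The step needs regioselectivity, secured because C6 is the β-carbon of both acceptors and meets the most nucleophilic diene terminus, and it needs ring closure to outrun Michael addition, silyl transfer and β-elimination of O1, which is favoured by a non-polar solvent, the absence of Lewis acids and, if required, high pressure.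

**Step 11**
Reactants: 23 (2R,3R)-2-Ar-3-(tert-butyldimethylsilyloxy)-5-hydroxy-7-methoxy-8-prenylchroman-4-one
Product: 24 (2R,3R)-3,5-dihydroxy-2-(3-hydroxy-4-methoxyphenyl)-7-methoxy-8-prenylchroman-4-one (target)
Conditions: HF·pyridine, pyridine, THF, 0 °C → rt
Reagents that add atoms: none
Why: Fluoride-driven cleavage of both silyl ethers under weakly acidic buffered conditions avoids the base-induced ring opening, C2/C3 epimerisation and air oxidation typical of dihydroflavonols, and dilute HF·pyridine leaves the prenyl group and the methyl ethers untouched.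

**Compound list**

1 | isovanillin | COc1ccc(C=O)cc1O | starting material
2 | 3-(tert-butyldimethylsilyloxy)-4-methoxybenzaldehyde | COc1ccc(C=O)cc1O[Si](C)(C)C(C)(C)C | intermediate
3 | (E)-1-methoxy-3-(trimethylsilyloxy)buta-1,3-diene | CO/C=C/C(=C)O[Si](C)(C)C | starting material
4 | (S,E)-5-Ar-1-methoxy-5-(trimethylsilyloxy)pent-1-en-3-one | COc1ccc([C@H](CC(=O)/C=C/OC)O[Si](C)(C)C)cc1O[Si](C)(C)C(C)(C)C | intermediate
5 | (S)-2-Ar-2,3-dihydro-4H-pyran-4-one | COc1ccc([C@H]2OC=CC(=O)C2)cc1O[Si](C)(C)C(C)(C)C | intermediate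
6 | sodium (S)-2-Ar-2H-pyran-4-olate | COc1ccc([C@H]2OC=CC([O-])=C2)cc1O[Si](C)(C)C(C)(C)C.[Na+] | intermediate
7 | (2R,3R)-2-Ar-3-hydroxy-2,3-dihydro-4H-pyran-4-one | COc1ccc([C@H]2OC=CC(=O)[C@@H]2O)cc1O[Si](C)(C)C(C)(C)C | intermediate
8 | (2R,3R)-2-Ar-3-(TBS-oxy)-2,3-dihydro-4H-pyran-4-one | COc1ccc([C@H]2OC=CC(=O)[C@@H]2O[Si](C)(C)C(C)(C)C)cc1O[Si](C)(C)C(C)(C)C | intermediate
9 | (2R,3R)-2-Ar-6-chloro-5-(phenylsulfanyl)-3-(TBS-oxy)tetrahydropyran-4-one (C5, C6 not defined) | COc1ccc([C@H]2OC(Cl)C(Sc3ccccc3)C(=O)[C@@H]2O[Si](C)(C)C(C)(C)C)cc1O[Si](C)(C)C(C)(C)C | intermediate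
10 | (2R,3R)-2-Ar-5-(phenylsulfanyl)-3-(TBS-oxy)-2,3-dihydro-4H-pyran-4-one | COc1ccc([C@H]2OC=C(Sc3ccccc3)C(=O)[C@@H]2O[Si](C)(C)C(C)(C)C)cc1O[Si](C)(C)C(C)(C)C | intermediate
11 | (2R,3R)-2-Ar-5-(phenylsulfinyl)-3-(TBS-oxy)-2,3-dihydro-4H-pyran-4-one (sulfur not defined) | COc1ccc([C@H]2OC=C(S(=O)c3ccccc3)C(=O)[C@@H]2O[Si](C)(C)C(C)(C)C)cc1O[Si](C)(C)C(C)(C)C | intermediate
12 | methyl acetoacetate | COC(=O)CC(C)=O | starting material
13 | prenyl bromide (1-bromo-3-methylbut-2-ene) | CC(C)=CCBr | starting material
14 | sodium lithium dianion of methyl acetoacetate | COC([O-])=CC([O-])=C.[Na+].[Li+] | intermediate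
15 | methyl 7-methyl-3-oxooct-6-enoate | COC(=O)CC(=O)CCC=C(C)C | intermediate
16 | methyl 3,3-dimethoxy-7-methyloct-6-enoate | COC(=O)CC(OC)(OC)CCC=C(C)C | intermediate
17 | methyl (E)-3-methoxy-7-methylocta-2,6-dienoate | COC(=O)/C=C(OC)\CCC=C(C)C | intermediate
18 | lithium dienolate of 17 | COC([O-])=C/C(OC)=C/CC=C(C)C.[Li+] | intermediate
19 | (3Z)-1,3-dimethoxy-7-methyl-1-(trimethylsilyloxy)octa-1,3,6-triene (C1=C2 geometry not defined) | COC(O[Si](C)(C)C)=C/C(OC)=C/CC=C(C)C | intermediate
20 | (2R,3R)-2-Ar-5,7-dimethoxy-4a-(phenylsulfinyl)-8-prenyl-3-(TBS-oxy)-5-(TMS-oxy)-4a,5,8,8a-tetrahydrochroman-4-one (cis-fused; C4a, C5, C8, C8a, S not defined) | COc1ccc([C@H]2OC3C(CC=C(C)C)C(OC)=CC(OC)(O[Si](C)(C)C)C3(S(=O)c4ccccc4)C(=O)[C@@H]2O[Si](C)(C)C(C)(C)C)cc1O[Si](C)(C)C(C)(C)C | intermediate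
21 | (2R,3R)-2-Ar-5,7-dimethoxy-8-prenyl-3-(TBS-oxy)-5-(TMS-oxy)-5,8-dihydrochroman-4-one (C5, C8 not defined) | COc1ccc([C@H]2OC3=C(C(=O)[C@@H]2O[Si](C)(C)C(C)(C)C)C(OC)(O[Si](C)(C)C)C=C(OC)C3CC=C(C)C)cc1O[Si](C)(C)C(C)(C)C | intermediate
22 | 5-O-trimethylsilyl ether of 23 | COc1ccc([C@H]2Oc3c(CC=C(C)C)c(OC)cc(O[Si](C)(C)C)c3C(=O)[C@@H]2O[Si](C)(C)C(C)(C)C)cc1O[Si](C)(C)C(C)(C)C | intermediate
23 | (2R,3R)-2-Ar-5-hydroxy-7-methoxy-8-prenyl-3-(TBS-oxy)chroman-4-one | COc1ccc([C@H]2Oc3c(CC=C(C)C)c(OC)cc(O)c3C(=O)[C@@H]2O[Si](C)(C)C(C)(C)C)cc1O[Si](C)(C)C(C)(C)C | intermediate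
24 | (2R,3R)-3,5-dihydroxy-2-(3-hydroxy-4-methoxyphenyl)-7-methoxy-8-prenylchroman-4-one | COc1ccc([C@H]2Oc3c(CC=C(C)C)c(OC)cc(O)c3C(=O)[C@@H]2O)cc1O | target

Total step count: 11. Longest linear sequence: 8 (steps 1–6, 10, 11).

**Steps most likely to fail**

1. **Step 10.**
 - What may go wrong: the cycloaddition onto a donor-substituted alkene may be too slow. Alternatively, the reaction may divert into stepwise vinylogous Michael addition with silyl transfer, followed by expulsion of O1 and opening of ring C.
 - Fallback (known chemistry; sets out from 1, comes back at 23): ring A is taken from a preformed phloroglucinol and the prenyl group is moved to C8 at the end. Isovanillin 1 is treated with MOMCl/iPr2NEt to give 4-methoxy-3-(methoxymethoxy)benzaldehyde F1. Purchased 2',6'-dihydroxy-4'-methoxyacetophenone F2 is protected twice (NaH, MOMCl, DMF) to give 4'-methoxy-2',6'-bis(methoxymethoxy)acetophenone F3. Claisen–Schmidt condensation of the two (KOH, EtOH) gives the (E)-chalcone F4. Juliá–Colonna epoxidation (poly-L-leucine, urea–H2O2, DBU, THF) gives the (αR,βS)-epoxy ketone F5. HCl in MeOH removes the three MOM groups, and a freed ortho-phenol opens the epoxide at the benzylic carbon. The intact C3 centre steers closure to the trans product, and ring A is still symmetric, so either ortho-hydroxyl leads to the same (2R,3R)-3,5,3'-trihydroxy-7,4'-dimethoxyflavanone F6. TBSCl/imidazole silylates O3 and O3' but not the chelated 5-OH, giving the 3,3'-bis-TBS ether F7. Mitsunobu etherification with prenol (PPh3, DIAD) gives the 5-O-prenyl ether F8. Eu(fod)3-catalysed Claisen–Cope rearrangement (C6, then C8) delivers 23.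

2. **Step 3.**
 - What may go wrong: the enolate may open by loss of O1 from C2 before oxygen transfer, which would also erase C2. Anti-facial selectivity may also be incomplete.
 - Fallback (sets out from 5, comes back at 7): the free enolate is avoided by manganese(III) acetate α'-acetoxylation of the enone in refluxing benzene, which should deliver acetate anti to the aryl group and give the (2R,3R)-3-acetoxy pyranone F9. Acid-catalysed methanolysis (cat. p-TsOH, MeOH, rt) then liberates 7.

3. **Step 5.**
 - What may go wrong: attack of the sulfenyl chloride on the acceptor-deactivated enol ether may be sluggish. Sulfenylation of the electron-rich aryl ring may compete. O1 may be lost in place of chloride during the elimination.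
 - Fallback (sets out from 8, comes back at 10): the C–S bond is made by cross-coupling. Nucleophile-catalysed α-iodination (I2, pyridine, CH2Cl2) gives the 5-iodo pyranone F10. Palladium-catalysed thiolation (PhSH, Pd2(dba)3, Xantphos, iPr2NEt, dioxane, 80 °C) then gives 10.

**Further compounds**

F1 | step 10 | 4-methoxy-3-(methoxymethoxy)benzaldehyde | COCOc1cc(C=O)ccc1OC
F2 | step 10 | 2',6'-dihydroxy-4'-methoxyacetophenone (purchased) | CC(=O)c1c(O)cc(OC)cc1O
F3 | step 10 | 4'-methoxy-2',6'-bis(methoxymethoxy)acetophenone | COCOc1cc(OC)cc(OCOC)c1C(C)=O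
F4 | step 10 | (E)-3-[4-methoxy-3-(methoxymethoxy)phenyl]-1-[4-methoxy-2,6-bis(methoxymethoxy)phenyl]prop-2-en-1-one | COCOc1cc(/C=C/C(=O)c2c(OCOC)cc(OC)cc2OCOC)ccc1OC
F5 | step 10 | [(2R,3S)-3-[4-methoxy-3-(methoxymethoxy)phenyl]oxiran-2-yl][4-methoxy-2,6-bis(methoxymethoxy)phenyl]methanone | COCOc1cc([C@@H]2O[C@H]2C(=O)c2c(OCOC)cc(OC)cc2OCOC)ccc1OC
F6 | step 10 | (2R,3R)-3,5-dihydroxy-2-(3-hydroxy-4-methoxyphenyl)-7-methoxychroman-4-one | COc1ccc([C@H]2Oc3cc(OC)cc(O)c3C(=O)[C@@H]2O)cc1O
F7 | step 10 | (2R,3R)-2-Ar-5-hydroxy-7-methoxy-3-(TBS-oxy)chroman-4-one | COc1ccc([C@H]2Oc3cc(OC)cc(O)c3C(=O)[C@@H]2O[Si](C)(C)C(C)(C)C)cc1O[Si](C)(C)C(C)(C)C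
F8 | step 10 | (2R,3R)-2-Ar-7-methoxy-5-(prenyloxy)-3-(TBS-oxy)chroman-4-one | COc1ccc([C@H]2Oc3cc(OC)cc(OCC=C(C)C)c3C(=O)[C@@H]2O[Si](C)(C)C(C)(C)C)cc1O[Si](C)(C)C(C)(C)C
F9 | step 3 | (2R,3R)-3-acetoxy-2-Ar-2,3-dihydro-4H-pyran-4-one | COc1ccc([C@H]2OC=CC(=O)[C@@H]2OC(C)=O)cc1O[Si](C)(C)C(C)(C)C
F10 | step 5 | (2R,3R)-2-Ar-5-iodo-3-(TBS-oxy)-2,3-dihydro-4H-pyran-4-one | COc1ccc([C@H]2OC=C(I)C(=O)[C@@H]2O[Si](C)(C)C(C)(C)C)cc1O[Si](C)(C)C(C)(C)C
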